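1. Sunday's flask cannot make more product: at 4.00 h its other capture product and target together stand at 100% of the substrate charged. Its target reads 32.1% at 1.00 h and 32.8% at 4.00 h. So I take the ratio as final once substrate is used, and I reckon Thursday's flask up to that point.

| flask | substrate | first nucleophile | second nucleophile | capture agent | remark | time |
|---|---|---|---|---|---|---|
| Thursday's | 0.19 M | 1 equiv | 2.5 equiv | 9.5 mM | the very flask that is asked about, followed so far |  |
| Sunday's | 0.19 M | 0.67 equiv | 2.5 equiv | 9.5 mM | run made earlier |  |
| flask | 0.19 M | 1.00 equiv | 2.50 equiv | 9.50 mM |  | 6.0 h |

- Thursday's (time / min: other capture product / %, target / %): 6.00: 21.3, 17.3; 12.0: 35.0, 28.1; 30.0: 52.0, 39.6; 80.0: 57.2, 41.7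
- Sunday's (time / h: other capture product / %, target / %): 1.00: 66.6, 32.1; 2.00: 66.7, 32.7; 3.00: 66.9, 32.4; 4.00: 67.3, 32.8

(each reading ± 0.3 percentage points)

1. ratio of other capture product to target at 40 s
2. ratio of other capture product to target at 15 min
3. ratio of other capture product to target at 6.0 h
4. which of other capture product and target there is more of at 6.0 h

- the numbers in the tables scatter with a standard deviation of 0.3 percentage points
- a reading or a percentage of target counts all its forms, free or not

2. I assume both nucleophiles compete for one feed, each in proportion to what is left of it. The preference is how fast a unit of second nucleophile reacts against a unit of first. Thursday's first reading, with levels taken as charged, gives 0.492.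
3. Holding that reading's ratio, 1.23, I reckon Thursday's target ending at 44.8% of the substrate.
4. The preference times the midway levels then gives an end ratio of 1.41.
5. Step 2 is the weak link: Thursday's target already reads 17.3% at 6.00 min, so the levels no longer stand as charged. Following the levels, the fraction of second nucleophile left equals the fraction of first left raised to one power, the preference (selectivity factor). Sunday's last reading gives 0.466. Thursday's first gives 0.469, from a different charge.
6. For Thursday's flask I now get 1.17 at 40 s. Steps 3 and 4 repeated give 1.35 at 6.0 h, so other capture product leads.
7. The first reading, read as first-order loss, puts 70.5% of the substrate used at 15 min. The same midway reckoning gives 1.29.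

The forecast gives 1.2, 1.26 and 2.5 with other capture product ahead, and holds that “draining should continue”.

Thursday's flask gives 1.18, 1.29 and 1.34, with other capture product at 57.0% and target at 42.4%.

    first nucleophile + open intermediate → target (k = 0.152 M⁻¹ s⁻¹)
    substrate → open intermediate (k = 0.00143 s⁻¹)
    2 substrate → homo dimer (k = 3.38 × 10⁻⁵ M⁻¹ s⁻¹)
    open intermediate + capture agent → trapped intermediate (k = 0.00426 M⁻¹ s⁻¹)
    crystals ⇌ target, rate k5*(cs5 - [target]) while solid is left; crystals form when [target] > cs5 (solubility = 2.40 mM, k = 0.0209 s⁻¹)
    second nucleophile + open intermediate → other capture product (k = 0.0713 M⁻¹ s⁻¹)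

At 0.135 h open intermediate goes to other capture product 1.3 times as fast as to target. By 1.20 h that path has 99.8% of its turnover up to 6.0 h behind it. In this flask at 6.00 h, the 57.6% of first nucleophile left, raised to the preference, gives 77.3%; the flask holds 77.2% of its second nucleophile charge.

In a neighbour flask with 0.600 equiv of first nucleophile, the preference starts the ratio at 1.94, and the midway reckoning ends it at 2.35. That neighbour flask gives 1.96 at 40 s and 2.31 at 6.0 h, with target at 30.0%.

Readings and results stem from a simulated flask for an exercise; scatter was added.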